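**Plan**
- Retrosynthetic cuts, in order: the C6–C(quaternary) bond of the 1,1-dimethylallyl group (back to a 5-O-prenyl ether), then C4–C4a of ring C, then O1–C2, then C2–C3.
- Enabling feature: the C4 carbonyl is bonded to ring A at C4a, the carbon ortho to the O1-bearing C8a. An aryl anion at C4a of a benzylic aryl ether that already holds C2, C3 and a C4 amide can therefore close ring C with a single C–C bond.
- Forward order: the C2–C3–C4 chain is built on ring B from 3,4-dihydroxybenzoic acid and a ring A bromophenol is made from phloroglucinol. They are joined at O1–C2, ring C (the only ring formed) is closed at C4–C4a, and the side chain is then placed at C6 by prenylation of O5 and Claisen shift before deprotection.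
- Stereochemistry: C2 is the only stereocentre. It is set as the (R)-carbinol by ruthenium/(S)-BINAP hydrogenation of a β-keto amide and inverted to (S) in the Mitsunobu etherification. All later steps are neutral or acidic, so the flavanone is not opened.

Key step: step 8

Assumption: with β-aryl β-keto amides the (S)-BINAP ruthenium catalyst is taken to give the (R)-carbinol, the sense known for benzoylacetic acid derivatives; if the carbinol proves to be (S), the (R)-ligand is used and nothing else changes.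

**Route**

Step 1
Reactants: 1 phloroglucinol
Product: 2 3,5-bis(methoxymethoxy)phenol
Conditions: MOMCl (2.0 equiv), i-Pr2NEt (2.2 equiv), DMF, 0 °C → rt
Reagents that add atoms: chloromethyl methyl ether, COCCl
Why: Williamson-type O-alkylation of the symmetric triphenol with two equivalents of MOMCl should give the bis-ether as the main component of a statistical mixture, from which the mono- and tris-ethers are removed by chromatography.

Step 2
Reactants: 2 3,5-bis(methoxymethoxy)phenol
Product: 3 2-bromo-3,5-bis(methoxymethoxy)phenol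
Conditions: NBS (1.0 equiv), i-Pr2NH (10 mol%), CH2Cl2, −40 °C
Reagents that add atoms: N-bromosuccinimide, O=C1CCC(=O)N1Br
Why: Amine-catalysed ortho-bromination of a phenol with NBS (electrophilic aromatic substitution) should deliver bromine from the hydrogen-bonded N-bromoamine to one of the two equivalent carbons next to the free hydroxyl and not to the more crowded carbon between the two MOM ethers.

Step 3
Reactants: 4 3,4-dihydroxybenzoic acid
Product: 5 tert-butyldimethylsilyl 3,4-bis(tert-butyldimethylsilyloxy)benzoate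
Conditions: TBSCl (3.3 equiv), imidazole (6.6 equiv), DMF, rt
Reagents that add atoms: tert-butyldimethylsilyl chloride, CC(C)(C)[Si](C)(C)Cl
Why: Silylation with TBSCl and imidazole caps both phenols and the acid, the silyl ester serving only as a neutral precursor of the acid chloride.

Step 4
Reactants: 5 tert-butyldimethylsilyl 3,4-bis(tert-butyldimethylsilyloxy)benzoate
Product: 6 3,4-bis(tert-butyldimethylsilyloxy)benzoyl chloride
Conditions: (COCl)2 (1.2 equiv), DMF (cat.), CH2Cl2, 0 °C → rt; concentrate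
Reagents that add atoms: oxalyl chloride, O=C(Cl)C(=O)Cl
Why: Silyl esters react with oxalyl chloride and catalytic DMF (Vilsmeier-type chloride transfer) to give acid chlorides directly without liberating HCl, so the aryl silyl ethers should survive.

Step 5
Reactants: 6 3,4-bis(tert-butyldimethylsilyloxy)benzoyl chloride, 7 N-methoxy-N-methylacetamide
Product: 9 3-[3,4-bis(tert-butyldimethylsilyloxy)phenyl]-N-methoxy-N-methyl-3-oxopropanamide, via lithium enolate of N-methoxy-N-methylacetamide 8 (not isolated)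
Conditions: 7 (2.2 equiv), LiN(i-Pr)2 (2.2 equiv), THF, −78 °C; then 6, −78 °C; aq NH4Cl
Reagents that add atoms: none
Why: Crossed Claisen-type C-acylation of the amide lithium enolate by the acid chloride should give the β-keto amide, the second equivalent of enolate removing its acidic C2 proton so that the product is held as its enolate and not acylated again before the quench.

Step 6
Reactants: 9 3-[3,4-bis(tert-butyldimethylsilyloxy)phenyl]-N-methoxy-N-methyl-3-oxopropanamide
Product: 10 (3R)-3-[3,4-bis(tert-butyldimethylsilyloxy)phenyl]-3-hydroxy-N-methoxy-N-methylpropanamide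
Conditions: [RuCl(p-cymene)((S)-BINAP)]Cl (1 mol%), H2 (30 bar), EtOH–CH2Cl2, 40 °C
Reagents that add atoms: none
Why: Noyori asymmetric hydrogenation of a β-keto amide proceeds through the ketone/amide chelate on ruthenium, and the (S)-BINAP ligand should select the ketone face that gives the (R)-carbinol, which is the new stereocentre.

Step 7
Reactants: 10 (3R)-3-[3,4-bis(tert-butyldimethylsilyloxy)phenyl]-3-hydroxy-N-methoxy-N-methylpropanamide, 3 2-bromo-3,5-bis(methoxymethoxy)phenol
Product: 11 (3S)-3-[2-bromo-3,5-bis(methoxymethoxy)phenoxy]-3-[3,4-bis(tert-butyldimethylsilyloxy)phenyl]-N-methoxy-N-methylpropanamide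
Conditions: PPh3 (1.5 equiv), DIAD (1.5 equiv), 3 (1.2 equiv), toluene, 0 °C → rt
Reagents that add atoms: none
Why: In this Mitsunobu etherification the acidic ortho-bromophenol displaces the alkoxyphosphonium ion by SN2 attack with inversion, turning the (R)-carbinol into the (S)-benzylic aryl ether, while the non-polar solvent and low temperature disfavour ionisation and elimination.

Step 8
Reactants: 11 (3S)-3-[2-bromo-3,5-bis(methoxymethoxy)phenoxy]-3-[3,4-bis(tert-butyldimethylsilyloxy)phenyl]-N-methoxy-N-methylpropanamide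
Product: 14 (2S)-2-[3,4-bis(tert-butyldimethylsilyloxy)phenyl]-5,7-bis(methoxymethoxy)chroman-4-one, via C4a aryllithium 12 (not isolated), via chelated tetrahedral lithium alkoxide 13 (not isolated)
Conditions: t-BuLi (2.1 equiv, added to 11), THF, −95 → −78 °C; aq NH4Cl at −78 °C
Reagents that add atoms: none
Why: Bromine–lithium exchange at C4a (the second equivalent of t-BuLi destroys the t-BuBr formed) gives an aryllithium flanked by two ether oxygens, which adds to the amide carbonyl to give the five-membered N-methoxy lithium chelate 13; this tetrahedral species does not collapse before the quench, so the ketone is released only on work-up and is not attacked a second time. The closest known reaction is the Parham cyclisation (anionic cycloacylation) of 3-(2-bromoaryloxy)alkanoic Weinreb amides to chroman-4-ones. Ring C closes in a 6-exo-trig mode by formation of C4–C4a. No stereocentre is created, and C2 is preserved because no bond to it is made or broken and no acid is present that could ionise the benzylic ether. The selectivity required is exchange and ring closure ahead of deprotonation at C3 (which would expel the aryloxide) and ahead of direct addition of t-BuLi to the amide; it should be secured by the very fast exchange of an aryl bromide with two ortho oxygen substituents at −95 °C, by the intramolecular six-membered capture of the carbonyl, and by adding the base to the substrate so that free t-BuLi does not accumulate.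

Step 9
Reactants: 14 (2S)-2-[3,4-bis(tert-butyldimethylsilyloxy)phenyl]-5,7-bis(methoxymethoxy)chroman-4-one
Product: 15 (2S)-2-[3,4-bis(tert-butyldimethylsilyloxy)phenyl]-5-hydroxy-7-(methoxymethoxy)chroman-4-one
Conditions: MgBr2·OEt2 (3 equiv), CH2Cl2–Et2O, 0 °C → rt; aq NH4Cl
Reagents that add atoms: none
Why: In this chelation-directed ether cleavage, magnesium held between the C4 carbonyl and O5 should activate only the peri MOM acetal toward bromide, as in the classical selective 5-O-dealkylation of flavonoids, while the 7-MOM ether and the aryl silyl ethers cannot chelate and should stay.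

Step 10
Reactants: 15 (2S)-2-[3,4-bis(tert-butyldimethylsilyloxy)phenyl]-5-hydroxy-7-(methoxymethoxy)chroman-4-one, 16 3-methylbut-2-en-1-ol
Product: 17 (2S)-2-[3,4-bis(tert-butyldimethylsilyloxy)phenyl]-7-(methoxymethoxy)-5-(3-methylbut-2-enyloxy)chroman-4-one
Conditions: 16 (1.5 equiv), PPh3 (1.5 equiv), DIAD (1.5 equiv), THF, 0 °C → rt
Reagents that add atoms: none
Why: Mitsunobu O-alkylation of the hydrogen-bonded 5-hydroxyl with the primary allylic alcohol proceeds by SN2 attack at the CH2 carbon and avoids the basic alkylation conditions that would open the flavanone to the chalcone and racemise C2.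

Step 11
Reactants: 17 (2S)-2-[3,4-bis(tert-butyldimethylsilyloxy)phenyl]-7-(methoxymethoxy)-5-(3-methylbut-2-enyloxy)chroman-4-one
Product: 19 (2S)-2-[3,4-bis(tert-butyldimethylsilyloxy)phenyl]-5-hydroxy-7-(methoxymethoxy)-6-(2-methylbut-3-en-2-yl)chroman-4-one, via C6 ortho-dienone 18 (not isolated)
Conditions: Eu(fod)3 (10 mol%; fod = 6,6,7,7,8,8,8-heptafluoro-2,2-dimethyloctane-3,5-dionate), CHCl3, 50 °C
Reagents that add atoms: none
Why: In this Lewis-acid-catalysed aromatic Claisen rearrangement the [3,3] shift of the O5 prenyl group can reach only C6 (C4a is substituted) and inverts the allyl unit, so the 1,1-dimethylallyl group and its quaternary carbon form directly and the dienone should enolise to the chelated phenol at a temperature that leaves C2 untouched.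

Step 12
Reactants: 19 (2S)-2-[3,4-bis(tert-butyldimethylsilyloxy)phenyl]-5-hydroxy-7-(methoxymethoxy)-6-(2-methylbut-3-en-2-yl)chroman-4-one
Product: 20 (2S)-2-(3,4-dihydroxyphenyl)-5,7-dihydroxy-6-(2-methylbut-3-en-2-yl)chroman-4-one
Conditions: HCl (1.25 M in MeOH), MeOH–THF, 40 °C
Reagents that add atoms: none
Why: Acid-catalysed methanolysis should cleave the MOM acetal and both aryl silyl ethers in one operation, while the acidic medium keeps C2 configurationally stable (no enolate-driven ring opening) and is too mild to protonate the monosubstituted alkene.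

**Compound list**
1 | phloroglucinol | Oc1cc(O)cc(O)c1 | starting material
2 | 3,5-bis(methoxymethoxy)phenol | COCOc1cc(O)cc(OCOC)c1 | intermediate
3 | 2-bromo-3,5-bis(methoxymethoxy)phenol | COCOc1cc(O)c(Br)c(OCOC)c1 | intermediate
4 | 3,4-dihydroxybenzoic acid | O=C(O)c1ccc(O)c(O)c1 | starting material
5 | tert-butyldimethylsilyl 3,4-bis(tert-butyldimethylsilyloxy)benzoate | CC(C)(C)[Si](C)(C)OC(=O)c1ccc(O[Si](C)(C)C(C)(C)C)c(O[Si](C)(C)C(C)(C)C)c1 | intermediate
6 | 3,4-bis(tert-butyldimethylsilyloxy)benzoyl chloride | O=C(Cl)c1ccc(O[Si](C)(C)C(C)(C)C)c(O[Si](C)(C)C(C)(C)C)c1 | intermediate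
7 | N-methoxy-N-methylacetamide | CON(C)C(C)=O | starting material
8 | lithium enolate of N-methoxy-N-methylacetamide | C=C(O[Li])N(C)OC | intermediate
9 | 3-[3,4-bis(tert-butyldimethylsilyloxy)phenyl]-N-methoxy-N-methyl-3-oxopropanamide | CON(C)C(=O)CC(=O)c1ccc(O[Si](C)(C)C(C)(C)C)c(O[Si](C)(C)C(C)(C)C)c1 | intermediate
10 | (3R)-3-[3,4-bis(tert-butyldimethylsilyloxy)phenyl]-3-hydroxy-N-methoxy-N-methylpropanamide | CON(C)C(=O)C[C@@H](O)c1ccc(O[Si](C)(C)C(C)(C)C)c(O[Si](C)(C)C(C)(C)C)c1 | intermediate
11 | (3S)-3-[2-bromo-3,5-bis(methoxymethoxy)phenoxy]-3-[3,4-bis(tert-butyldimethylsilyloxy)phenyl]-N-methoxy-N-methylpropanamide | CON(C)C(=O)C[C@@H](c1ccc(O[Si](C)(C)C(C)(C)C)c(O[Si](C)(C)C(C)(C)C)c1)Oc1cc(OCOC)cc(OCOC)c1Br | intermediate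
12 | (3S)-3-[3,4-bis(tert-butyldimethylsilyloxy)phenyl]-3-[2-lithio-3,5-bis(methoxymethoxy)phenoxy]-N-methoxy-N-methylpropanamide | CON(C)C(=O)C[C@@H](c1ccc(O[Si](C)(C)C(C)(C)C)c(O[Si](C)(C)C(C)(C)C)c1)Oc1cc(OCOC)cc(OCOC)c1[Li] | intermediate
13 | lithium (2S)-2-[3,4-bis(tert-butyldimethylsilyloxy)phenyl]-4-[methoxy(methyl)amino]-5,7-bis(methoxymethoxy)chroman-4-olate (both C4 epimers) | CON(C)C1(O[Li])C[C@@H](c2ccc(O[Si](C)(C)C(C)(C)C)c(O[Si](C)(C)C(C)(C)C)c2)Oc2cc(OCOC)cc(OCOC)c21 | intermediate
14 | (2S)-2-[3,4-bis(tert-butyldimethylsilyloxy)phenyl]-5,7-bis(methoxymethoxy)chroman-4-one | O=C1C[C@@H](c2ccc(O[Si](C)(C)C(C)(C)C)c(O[Si](C)(C)C(C)(C)C)c2)Oc2cc(OCOC)cc(OCOC)c12 | intermediate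
15 | (2S)-2-[3,4-bis(tert-butyldimethylsilyloxy)phenyl]-5-hydroxy-7-(methoxymethoxy)chroman-4-one | O=C1C[C@@H](c2ccc(O[Si](C)(C)C(C)(C)C)c(O[Si](C)(C)C(C)(C)C)c2)Oc2cc(OCOC)cc(O)c12 | intermediate
16 | 3-methylbut-2-en-1-ol | CC(C)=CCO | starting material
17 | (2S)-2-[3,4-bis(tert-butyldimethylsilyloxy)phenyl]-7-(methoxymethoxy)-5-(3-methylbut-2-enyloxy)chroman-4-one | O=C1C[C@@H](c2ccc(O[Si](C)(C)C(C)(C)C)c(O[Si](C)(C)C(C)(C)C)c2)Oc2cc(OCOC)cc(OCC=C(C)C)c12 | intermediate
18 | (2S)-2-[3,4-bis(tert-butyldimethylsilyloxy)phenyl]-7-(methoxymethoxy)-6-(2-methylbut-3-en-2-yl)-2,3-dihydro-4H-chromene-4,5(6H)-dione (both C6 epimers) | C=CC(C)(C)C1C(=O)C2=C(C=C1OCOC)O[C@H](c1ccc(O[Si](C)(C)C(C)(C)C)c(O[Si](C)(C)C(C)(C)C)c1)CC2=O | intermediate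
19 | (2S)-2-[3,4-bis(tert-butyldimethylsilyloxy)phenyl]-5-hydroxy-7-(methoxymethoxy)-6-(2-methylbut-3-en-2-yl)chroman-4-one | C=CC(C)(C)c1c(OCOC)cc2c(c1O)C(=O)C[C@@H](c1ccc(O[Si](C)(C)C(C)(C)C)c(O[Si](C)(C)C(C)(C)C)c1)O2 | intermediate
20 | (2S)-2-(3,4-dihydroxyphenyl)-5,7-dihydroxy-6-(2-methylbut-3-en-2-yl)chroman-4-one | C=CC(C)(C)c1c(O)cc2c(c1O)C(=O)C[C@@H](c1ccc(O)c(O)c1)O2 | target

**Step count**
Total: 12 steps. Longest linear sequence: 10 steps (4 to 20 through steps 3–12); the ring A branch (steps 1–2) joins at step 7.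

**Steps most likely to fail**

Step 7 (Mitsunobu etherification). The activated benzylic oxygen may leave by elimination toward the cinnamamide, because the C3 protons lie next to the amide, and partial ionisation of the electron-rich benzylic centre may erode the inversion. The fallback sets out from 10 and returns at 11; it forms the ether at the alcohol oxidation level, where C3 has no acidic proton and no carbonyl drives elimination.
- Reduction of the Weinreb amide of 10 with LiBH4 in THF–MeOH should give (1R)-1-[3,4-bis(tert-butyldimethylsilyloxy)phenyl]propane-1,3-diol F1.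
- Pivaloyl chloride in pyridine at 0 °C should acylate only the primary hydroxyl to give (3R)-3-[3,4-bis(tert-butyldimethylsilyloxy)phenyl]-3-hydroxypropyl 2,2-dimethylpropanoate F2.
- Mitsunobu reaction of F2 with 3 (PPh3, DIAD, toluene) should give (3S)-3-[2-bromo-3,5-bis(methoxymethoxy)phenoxy]-3-[3,4-bis(tert-butyldimethylsilyloxy)phenyl]propyl 2,2-dimethylpropanoate F3.
- i-Bu2AlH at −78 °C should remove the pivalate to give (3S)-3-[2-bromo-3,5-bis(methoxymethoxy)phenoxy]-3-[3,4-bis(tert-butyldimethylsilyloxy)phenyl]propan-1-ol F4.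
- TEMPO with PhI(OAc)2 in MeCN–water should oxidise F4 to (3S)-3-[2-bromo-3,5-bis(methoxymethoxy)phenoxy]-3-[3,4-bis(tert-butyldimethylsilyloxy)phenyl]propanoic acid F5.
- Coupling of F5 with N,O-dimethylhydroxylamine hydrochloride (EDC·HCl, HOBt, N-methylmorpholine, CH2Cl2, 0 °C) gives 11.

Step 11 (Claisen rearrangement). The C6 dienone 18 may undergo a second [3,3] shift (Cope) to C8 before it enolises, which would leave the side chain at C8 as a 3-methylbut-2-enyl group. The fallback sets out from 14 and returns at 19; it blocks C8 with bromine first.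
- NBS in DMF at 0 °C is expected to brominate the less hindered free position of ring A to give (2S)-8-bromo-2-[3,4-bis(tert-butyldimethylsilyloxy)phenyl]-5,7-bis(methoxymethoxy)chroman-4-one F6.
- MgBr2·OEt2 as in step 9 should give (2S)-8-bromo-2-[3,4-bis(tert-butyldimethylsilyloxy)phenyl]-5-hydroxy-7-(methoxymethoxy)chroman-4-one F7.
- Mitsunobu prenylation with 16 as in step 10 should give (2S)-8-bromo-2-[3,4-bis(tert-butyldimethylsilyloxy)phenyl]-7-(methoxymethoxy)-5-(3-methylbut-2-enyloxy)chroman-4-one F8.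
- Eu(fod)3 in CHCl3 should give (2S)-8-bromo-2-[3,4-bis(tert-butyldimethylsilyloxy)phenyl]-5-hydroxy-7-(methoxymethoxy)-6-(2-methylbut-3-en-2-yl)chroman-4-one F9, since a Cope shift to the brominated C8 has no way to aromatise.
- Bu3SnH with AIBN in toluene at 80 °C then removes the bromine and gives 19.

Step 8 (ring closure). t-BuLi may remove a C3 proton or add to the amide faster than it exchanges the bromine; the C3 anion would then expel the aryloxide and the O1–C2 bond would be lost. The fallback sets out from 2 and returns at 14; it changes the halogen and the metal so that no strongly basic reagent is needed.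
- Ortho-iodination of 2 (N-iodosuccinimide, i-Pr2NH cat., CH2Cl2) should give 2-iodo-3,5-bis(methoxymethoxy)phenol F10.
- Mitsunobu coupling of F10 with 10 as in step 7 should give (3S)-3-[3,4-bis(tert-butyldimethylsilyloxy)phenyl]-3-[2-iodo-3,5-bis(methoxymethoxy)phenoxy]-N-methoxy-N-methylpropanamide F11.
- i-PrMgCl·LiCl in THF (−40 → 0 °C) should perform iodine–magnesium exchange; the arylmagnesium species is too weakly basic to deprotonate C3 and should be acylated by the Weinreb amide in the same 6-exo mode, giving 14 after the quench.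

**Further compounds**
F1 | step 7 | (1R)-1-[3,4-bis(tert-butyldimethylsilyloxy)phenyl]propane-1,3-diol | OCC[C@@H](O)c1ccc(O[Si](C)(C)C(C)(C)C)c(O[Si](C)(C)C(C)(C)C)c1
F2 | step 7 | (3R)-3-[3,4-bis(tert-butyldimethylsilyloxy)phenyl]-3-hydroxypropyl 2,2-dimethylpropanoate | CC(C)(C)C(=O)OCC[C@@H](O)c1ccc(O[Si](C)(C)C(C)(C)C)c(O[Si](C)(C)C(C)(C)C)c1
F3 | step 7 | (3S)-3-[2-bromo-3,5-bis(methoxymethoxy)phenoxy]-3-[3,4-bis(tert-butyldimethylsilyloxy)phenyl]propyl 2,2-dimethylpropanoate | CC(C)(C)C(=O)OCC[C@@H](c1ccc(O[Si](C)(C)C(C)(C)C)c(O[Si](C)(C)C(C)(C)C)c1)Oc1cc(OCOC)cc(OCOC)c1Br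
F4 | step 7 | (3S)-3-[2-bromo-3,5-bis(methoxymethoxy)phenoxy]-3-[3,4-bis(tert-butyldimethylsilyloxy)phenyl]propan-1-ol | OCC[C@@H](c1ccc(O[Si](C)(C)C(C)(C)C)c(O[Si](C)(C)C(C)(C)C)c1)Oc1cc(OCOC)cc(OCOC)c1Br
F5 | step 7 | (3S)-3-[2-bromo-3,5-bis(methoxymethoxy)phenoxy]-3-[3,4-bis(tert-butyldimethylsilyloxy)phenyl]propanoic acid | OC(=O)C[C@@H](c1ccc(O[Si](C)(C)C(C)(C)C)c(O[Si](C)(C)C(C)(C)C)c1)Oc1cc(OCOC)cc(OCOC)c1Br
F6 | step 11 | (2S)-8-bromo-2-[3,4-bis(tert-butyldimethylsilyloxy)phenyl]-5,7-bis(methoxymethoxy)chroman-4-one | O=C1C[C@@H](c2ccc(O[Si](C)(C)C(C)(C)C)c(O[Si](C)(C)C(C)(C)C)c2)Oc2c(Br)c(OCOC)cc(OCOC)c12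
F7 | step 11 | (2S)-8-bromo-2-[3,4-bis(tert-butyldimethylsilyloxy)phenyl]-5-hydroxy-7-(methoxymethoxy)chroman-4-one | O=C1C[C@@H](c2ccc(O[Si](C)(C)C(C)(C)C)c(O[Si](C)(C)C(C)(C)C)c2)Oc2c(Br)c(OCOC)cc(O)c12
F8 | step 11 | (2S)-8-bromo-2-[3,4-bis(tert-butyldimethylsilyloxy)phenyl]-7-(methoxymethoxy)-5-(3-methylbut-2-enyloxy)chroman-4-one | O=C1C[C@@H](c2ccc(O[Si](C)(C)C(C)(C)C)c(O[Si](C)(C)C(C)(C)C)c2)Oc2c(Br)c(OCOC)cc(OCC=C(C)C)c12
F9 | step 11 | (2S)-8-bromo-2-[3,4-bis(tert-butyldimethylsilyloxy)phenyl]-5-hydroxy-7-(methoxymethoxy)-6-(2-methylbut-3-en-2-yl)chroman-4-one | C=CC(C)(C)c1c(OCOC)c(Br)c2c(c1O)C(=O)C[C@@H](c1ccc(O[Si](C)(C)C(C)(C)C)c(O[Si](C)(C)C(C)(C)C)c1)O2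
F10 | step 8 | 2-iodo-3,5-bis(methoxymethoxy)phenol | COCOc1cc(O)c(I)c(OCOC)c1
F11 | step 8 | (3S)-3-[3,4-bis(tert-butyldimethylsilyloxy)phenyl]-3-[2-iodo-3,5-bis(methoxymethoxy)phenoxy]-N-methoxy-N-methylpropanamide | CON(C)C(=O)C[C@@H](c1ccc(O[Si](C)(C)C(C)(C)C)c(O[Si](C)(C)C(C)(C)C)c1)Oc1cc(OCOC)cc(OCOC)c1I
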